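**Assumption:** the target SMILES has no stereocentres and no stereogenic double bonds, so Kanzonol L is achiral and the route needs no stereocontrol.

## Retrosynthetic overview

1. The γ-pyranone ring is closed last: an enaminone with MOM-masked ortho-phenols cyclises by intramolecular oxa-Michael addition and loss of Me2NH, with global MOM removal in the same step.
2. The enaminone comes from a deoxybenzoin and DMF-DMA; the deoxybenzoin comes from Pd-catalysed α-arylation of A-ring acetophenone **8** with B-ring chromenyl bromide **16**.
3. **8** comes from phloroglucinol: tris-MOM ether, then three successive directed ortho-lithiations (prenyl, prenyl, acetyl).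
4. **16** comes from resorcinol monobenzoate: para-bromination, MOM/benzoate exchange, tertiary propargyl ether, Claisen/oxa-6π.
5. Ring order: both benzene rings are bought; the 2,2-dimethylpyran ring forms in step 9; the γ-pyranone ring forms in step 12.

## Route

### Fragment A (acetophenone 8)

**Step 1**
Reactants: **1** phloroglucinol; **2** chloromethyl methyl ether (MOMCl)
Product: **3** 1,3,5-tris(methoxymethoxy)benzene
Conditions: NaH (3.6 equiv), MOMCl (3.6 equiv), DMF, 0 °C → rt
Reagents that add atoms: MOMCl, COCCl
Why: O-alkylation of the tris-phenoxide by the hard electrophile MOMCl (Williamson-type acetal formation) gives the tris-ether, whose OMOM groups direct the later lithiations.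

**Step 2**
Reactants: **3**; **4** prenyl bromide (1-bromo-3-methylbut-2-ene)
Product: **5** 1,3,5-tris(methoxymethoxy)-2-(3-methylbut-2-en-1-yl)benzene
Conditions: n-BuLi (1.1 equiv), THF, 0 °C, 1 h; then prenyl bromide, −78 °C → rt
Reagents that add atoms: prenyl bromide, CC(C)=CCBr
Why: Directed ortho-metalation of the H flanked by two OMOM groups, then SN2 alkylation at the primary allylic carbon, gives the linear prenyl group.

**Step 3**
Reactants: **5**; **4** prenyl bromide
Product: **6** 1,3,5-tris(methoxymethoxy)-2,4-bis(3-methylbut-2-en-1-yl)benzene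
Conditions: n-BuLi (1.1 equiv), THF, 0 °C; then prenyl bromide, −78 °C → rt
Reagents that add atoms: prenyl bromide, CC(C)=CCBr
Why: A second directed ortho-metalation at one of the two equivalent ring positions (each between two OMOM groups) is kinetically preferred over benzylic deprotonation.

**Step 4**
Reactants: **6**; **7** N-methoxy-N-methylacetamide
Product: **8** 1-[2,4,6-tris(methoxymethoxy)-3,5-bis(3-methylbut-2-en-1-yl)phenyl]ethan-1-one
Conditions: n-BuLi (1.1 equiv), TMEDA, THF, 0 °C; then MeC(O)N(OMe)Me, −78 → 0 °C; aq. NH4Cl
Reagents that add atoms: N-methoxy-N-methylacetamide, CC(=O)N(C)OC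
Why: A third directed ortho-metalation at the last ring H, then Weinreb-amide acylation; the chelated tetrahedral intermediate prevents over-addition.

### Fragment B (chromenyl bromide 16)

**Step 5**
Reactants: **9** 3-hydroxyphenyl benzoate (resorcinol monobenzoate); **10** N-bromosuccinimide
Product: **11** 2-bromo-5-hydroxyphenyl benzoate (Br para to the free OH, ortho to OBz)
Conditions: NBS (1.0 equiv), MeCN, 0 °C → rt; chromatography/recrystallisation to remove the minor ortho isomer
Reagents that add atoms: NBS, O=C1CCC(=O)N1Br
Why: Electrophilic aromatic bromination is directed para to the free phenol, the dominant donor, because the benzoate oxygen is deactivated.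

**Step 6**
Reactants: **11**; **2** MOMCl
Product: **12** 2-bromo-5-(methoxymethoxy)phenyl benzoate
Conditions: MOMCl (1.5 equiv), i-Pr2NEt, CH2Cl2, 0 °C → rt
Reagents that add atoms: MOMCl, COCCl
Why: Phenol O-alkylation under mild amine base leaves the benzoate and aryl bromide untouched and fixes which oxygen ends up as the free 4'-OH.

**Step 7**
Reactants: **12**
Product: **13** 2-bromo-5-(methoxymethoxy)phenol
Conditions: K2CO3, MeOH, rt
Reagents that add atoms: none
Why: Methanolysis (transesterification) of the aryl benzoate frees the phenol ortho to Br; the MOM ether and C–Br bond are inert to mild base.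

**Step 8**
Reactants: **13**; **14** 3-chloro-3-methylbut-1-yne
Product: **15** 1-bromo-4-(methoxymethoxy)-2-[(2-methylbut-3-yn-2-yl)oxy]benzene
Conditions: DBU (1.5 equiv), CuCl2·2H2O (1 mol %), MeCN, 0 °C → rt
Reagents that add atoms: 3-chloro-3-methylbut-1-yne, C#CC(C)(C)Cl
Why: Copper-catalysed O-propargylation (Godfrey conditions, via a Cu-acetylide/allenylidene) makes the hindered tertiary propargyl aryl ether without elimination.

**Step 9**
Reactants: **15**
Product: **16** 8-bromo-5-(methoxymethoxy)-2,2-dimethyl-2H-chromene
Conditions: N,N-diethylaniline, 190 °C (sealed tube or reflux)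
Reagents that add atoms: none
Why: Aromatic propargyl Claisen rearrangement, [1,5]-H shift and oxa-6π electrocyclisation form the chromene; the only open ortho position is the carbon between the two oxygens (the other carries Br), so one regioisomer forms.

### Union and endgame

**Step 10**
Reactants: **8**; **16**
Product: **17** 2-[5-(methoxymethoxy)-2,2-dimethyl-2H-chromen-8-yl]-1-[2,4,6-tris(methoxymethoxy)-3,5-bis(3-methylbut-2-en-1-yl)phenyl]ethan-1-one (deoxybenzoin)
Conditions: Pd2(dba)3 (2.5 mol %), XPhos (6 mol %), NaOt-Bu (2.2 equiv), toluene, 80 °C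
Reagents that add atoms: none (both partners are listed as reactants)
Why: Pd-catalysed ketone α-arylation of the unhindered methyl-ketone enolate with the electron-rich aryl bromide; the bulky ligand and the more acidic, more hindered product enolate stop the reaction at mono-arylation.

**Step 11**
Reactants: **17**; **18** N,N-dimethylformamide dimethyl acetal (DMF-DMA)
Product: **19** 3-(dimethylamino)-2-[5-(methoxymethoxy)-2,2-dimethyl-2H-chromen-8-yl]-1-[2,4,6-tris(methoxymethoxy)-3,5-bis(3-methylbut-2-en-1-yl)phenyl]prop-2-en-1-one (enaminone; E/Z irrelevant)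
Conditions: DMF-DMA (5 equiv), toluene, 100 °C
Reagents that add atoms: DMF-DMA, COC(OC)N(C)C
Why: Condensation of the doubly activated benzylic methylene with the amide acetal installs the future C-2 as a vinylogous amide under neutral conditions that all MOM ethers and alkenes tolerate.

**Step 12 (key ring closure)**
Reactants: **19**
Product: **20** Kanzonol L, 5,7-dihydroxy-3-(5-hydroxy-2,2-dimethyl-2H-chromen-8-yl)-6,8-bis(3-methylbut-2-en-1-yl)-4H-chromen-4-one
Conditions: 3 M aq. HCl, MeOH–THF, 50 °C, monitored and stopped at full conversion
Reagents that add atoms: none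
Why: Acid removes the MOM groups, and the freed ortho-phenol adds 6-endo to the β-carbon of the protonated enaminone (intramolecular oxa-Michael addition), then loses Me2NH to give the 4-pyranone. The two ortho oxygens are symmetry-equivalent, so one isoflavone forms, and no stereocentre is created.

## Compound list

1 | phloroglucinol | Oc1cc(O)cc(O)c1 | starting material
2 | chloromethyl methyl ether (MOMCl) | COCCl | starting material (reagent)
3 | 1,3,5-tris(methoxymethoxy)benzene | COCOc1cc(OCOC)cc(OCOC)c1 | intermediate
4 | prenyl bromide | CC(C)=CCBr | starting material (reagent)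
5 | 1,3,5-tris(methoxymethoxy)-2-(3-methylbut-2-en-1-yl)benzene | COCOc1cc(OCOC)c(CC=C(C)C)c(OCOC)c1 | intermediate
6 | 1,3,5-tris(methoxymethoxy)-2,4-bis(3-methylbut-2-en-1-yl)benzene | COCOc1cc(OCOC)c(CC=C(C)C)c(OCOC)c1CC=C(C)C | intermediate
7 | N-methoxy-N-methylacetamide | CC(=O)N(C)OC | starting material (reagent)
8 | 1-[2,4,6-tris(methoxymethoxy)-3,5-bis(3-methylbut-2-en-1-yl)phenyl]ethan-1-one | CC(=O)c1c(OCOC)c(CC=C(C)C)c(OCOC)c(CC=C(C)C)c1OCOC | intermediate
9 | 3-hydroxyphenyl benzoate | O=C(Oc1cccc(O)c1)c1ccccc1 | starting material
10 | N-bromosuccinimide | O=C1CCC(=O)N1Br | starting material (reagent)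
11 | 2-bromo-5-hydroxyphenyl benzoate | O=C(Oc1cc(O)ccc1Br)c1ccccc1 | intermediate
12 | 2-bromo-5-(methoxymethoxy)phenyl benzoate | COCOc1ccc(Br)c(OC(=O)c2ccccc2)c1 | intermediate
13 | 2-bromo-5-(methoxymethoxy)phenol | COCOc1ccc(Br)c(O)c1 | intermediate
14 | 3-chloro-3-methylbut-1-yne | C#CC(C)(C)Cl | starting material (reagent)
15 | 1-bromo-4-(methoxymethoxy)-2-[(2-methylbut-3-yn-2-yl)oxy]benzene | COCOc1ccc(Br)c(OC(C)(C)C#C)c1 | intermediate
16 | 8-bromo-5-(methoxymethoxy)-2,2-dimethyl-2H-chromene | COCOc1ccc(Br)c2OC(C)(C)C=Cc12 | intermediate
17 | deoxybenzoin (name in step 10) | COCOc1ccc(CC(=O)c2c(OCOC)c(CC=C(C)C)c(OCOC)c(CC=C(C)C)c2OCOC)c2OC(C)(C)C=Cc12 | intermediate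
18 | DMF-DMA | COC(OC)N(C)C | starting material (reagent)
19 | enaminone (name in step 11) | CN(C)C=C(C(=O)c1c(OCOC)c(CC=C(C)C)c(OCOC)c(CC=C(C)C)c1OCOC)c1ccc(OCOC)c2C=CC(C)(C)Oc12 | intermediate
20 | Kanzonol L | CC(C)=CCc1c(O)c(CC=C(C)C)c2occ(-c3ccc(O)c4c3OC(C)(C)C=C4)c(=O)c2c1O | target

## Step count

Total steps: 12 (fragment A: steps 1–4; fragment B: steps 5–9; union and endgame: steps 10–12).
Longest linear sequence: 8 steps (5 → 6 → 7 → 8 → 9 → 10 → 11 → 12), which is two thirds of the total.

## Three steps most likely to fail, with fallbacks

1. **Step 10 (Pd α-arylation of two hindered, electron-rich partners).** Fallback: change the union to a Suzuki–Miyaura coupling. Convert **16** to its pinacol boronate (n-BuLi, i-PrOBpin). Convert **8** to the 3-iodochromone by cleaving one ortho-MOM, DMF-DMA, then I2/pyridine (1.0 equiv, to spare the prenyl alkenes). The pyranone is then closed before the coupling, and MOM removal follows it.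

2. **Step 12 (acidic cyclisation and global deprotection; risk of acid-promoted prenyl-to-chroman cyclisation or MeOH addition to the chromene).** Fallback: separate ring closure from deprotection and avoid hot protic acid. Cleave only the carbonyl-chelated ortho-MOM of **17** (MgBr2·OEt2 or cat. HCl/MeOH, 0 °C). Let DMF-DMA formylate and cyclise the 2-hydroxy-deoxybenzoin thermally under neutral conditions. Remove the remaining three MOM groups with ZnBr2/n-PrSH in CH2Cl2 at 0 °C.

3. **Step 4 (acylation of a fully ortho-substituted aryllithium; enolisation of the Weinreb amide may compete).** Fallback: start with the ketone in place. Bis-C-prenylate commercial 2,4,6-trihydroxyacetophenone directly (prenyl bromide, aq. KOH, 0 °C; modest yield), then tris-MOM protect (NaH, MOMCl, DMF) to reach **8**.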